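All runs were generated by integration with made-up constants; noise was put on by code.

Take one equivalent of partner per starting material as the zero of the scale: at that charge each partner can make one target, so the shortfall is read directly.

| flask | starting material | partner | protic impurity | catalyst | remark | time |
|---|---|---|---|---|---|---|
| north-west | 0.027 M | 0.0033 M | 5.4 mM | 40 µM | run made earlier |  |
| north | 0.027 M | 0.027 M | 5.4 mM | 40 µM | run made earlier |  |
| north-east | 0.027 M | 0.20 M | 5.4 mM | 40 µM | run made earlier |  |
| delta | 0.027 M | 0.00300 M | 5.40 mM | 40 µM |  | 25 h |
| eta | 0.027 M | 0.0100 M | 5.40 mM | 40 µM |  | 25 h |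
| epsilon | 0.027 M | 0.0250 M | 5.40 mM | 40 µM |  | 25 h |
| theta | 0.027 M | 0.0800 M | 5.40 mM | 40 µM |  | 25 h |
| gamma | 0.027 M | 0.250 M | 5.40 mM | 40 µM |  | 25 h |

| run | time / h | target / % | starting material / % |
|---|---|---|---|
| north-west | 2.50 | 2 | 96 |
| north-west | 5.00 | 3 | 100 |
| north-west | 8.00 | 4 | 93 |
| north-west | 10.0 | 5 | 91 |
| north-west | 12.0 | 8 | 98 |
| north | 1.00 | 8 | 91 |
| north | 3.00 | 14 | 77 |
| north | 6.00 | 23 | 67 |
| north | 8.00 | 23 | 62 |
| north | 12.0 | 23 | 54 |
| north-east | 1.00 | 39 | 42 |
| north-east | 2.00 | 57 | 18 |
| north-east | 4.00 | 62 | 5 |
| north-east | 6.00 | 69 | 3 |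
| north-east | 12.0 | 75 | 5 |

(scatter of a reading: 2 percentage points)

- "hardly changes" means that all values lie within two and a half points (for a concentration: within two and a half percent of the largest)

1. [target] at the end for delta, eta, epsilon, theta, gamma, in this order
2. the shape of the row from first to last (falls all the way / rises all the way / hardly changes / falls, then rises / rises, then falls)

First ask what one equivalent gives. In the north run target stands at 23% from 6.00 h to 12.0 h while starting material falls on to 54%, so that run reads 0.230 for the partner yield, the target formed per partner charged.

Next ask whether this yield holds below one equivalent, where partner is the limiting reagent. Multiply it by the equivalents: north-west, at 0.122 equivalents, then gets 2.81% of the starting material charged. Its readings of 2% to 5% up to 10.0 h lie around that, but the last, 8%, stands higher. Accept the rule as a working estimate, with that last reading against it. My reckoning then gives 2.56% for delta, 8.52% for eta, 21.3% for epsilon and 68.1% for theta.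

Last, ask where the starting material caps the rule. The north-east run reaches 75% with starting material at 5%, so take that reading as the ceiling, which the rule meets at 3.26 equivalents. Gamma, at 9.26 equivalents, stands beyond this, so put it at 75%. My row rises all the way.

The forecast gives 0.0026 M, 0.0055 M, 0.0063 M, 0.013 M and 0.021 M, and its shape is rises all the way. It says delta “should use most of its” partner, which is 9.63% of the starting material charged, more than my figure.

The flask gives 4.25 × 10⁻⁴ M, 0.00156 M, 0.00453 M, 0.0143 M and 0.0200 M, and its shape is rises all the way.

    starting material + partner ⇌ target (K = 510 M⁻¹, k = 0.0590 M⁻¹ min⁻¹)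
    partner + protic impurity → quenched reagent (k = 0.180 M⁻¹ min⁻¹)
    starting material + partner ⇌ isomer of the product (K = 75.0 M⁻¹, k = 0.0260 M⁻¹ min⁻¹)
    target + catalyst ⇌ isomer of the product + catalyst, rate k4*[catalyst]*[target] forward; the back reaction follows from the equilibrium constant (k = 3.50 M⁻¹ min⁻¹)
    partner → decomposed reagent (k = 0.00180 min⁻¹)
    starting material + target → side product (k = 0.0310 M⁻¹ min⁻¹)

The partner yield at 25 h comes out at 0.181 in epsilon and 0.142 in delta, both less than the 0.230 read in the north run at 12.0 h. At the start of either flask, with equal charges of starting material and protic impurity, the forward step to target has a pseudo-first-order constant for partner of 0.00159 min⁻¹, less than the 0.00347 min⁻¹ of the steps to isomer of the product, quenched reagent and decomposed reagent together, which gives target, at that moment, a share of 0.314 of the partner being consumed.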